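Count the catalyst, not the starting material: that was my reply when you asked for a quick number on these flasks.

| flask | starting material | free catalyst | remark | time |
|---|---|---|---|---|
| green | 1.5 M (fed, over 2.0 min) | 3 mol% | run made earlier; the fed solution adds 1.0 times the starting volume |  |
| red | 1.5 M (fed, over 2.0 min) | 1 mol% | run made earlier; the fed solution adds 1.0 times the starting volume |  |
| Monday's | 0.40 M (fed, over 2.0 min) | 2 mol% | the fed solution adds 1.0 times the starting volume | 40 min |
| Tuesday's | 1.5 M (fed, over 2.0 min) | 2 mol% | the fed solution adds 1.0 times the starting volume | 40 min |
| Friday's | 3.0 M (fed, over 2.0 min) | 2 mol% | the fed solution adds 1.0 times the starting volume | 40 min |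
| Sunday's | 2.5 M (fed, over 2.0 min) | 2 mol% | the fed solution adds 1.0 times the starting volume | 40 min |
| Saturday's | 0.50 M (fed, over 2.0 min) | 2 mol% | the fed solution adds 1.0 times the starting volume | 40 min |

| run | time / min | product / % |
|---|---|---|
| green | 1.33 | 7.4 |
| green | 4.00 | 25.2 |
| green | 6.00 | 34.0 |
| green | 10.0 | 47.5 |
| green | 15.0 | 55.7 |
| green | 20.0 | 61.0 |
| green | 25.0 | 67.1 |
| red | 2.00 | 6.3 |
| red | 3.00 | 10.8 |
| red | 4.00 | 13.1 |
| red | 6.00 | 19.5 |
| red | 10.0 | 29.4 |
| red | 15.0 | 38.7 |
| red | 25.0 | 49.5 |

(scatter of a reading: 1 percentage point)

1. all flasks from highest to lowest amount of product, in percent of the starting material charged, at 40 min (Monday's / Tuesday's / Friday's / Sunday's / Saturday's)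
2. the amount of product, in percent of the starting material charged of the flask you put first, at 40 min
3. the amount of product, in percent of the starting material charged of the flask you put last, at 40 min

- every charge counts on the volume at the start, and the solution that is fed holds the whole dose
- the numbers in the tables scatter with a standard deviation of 1 percentage point
- percentages count the whole charge, also what has not yet gone in

The catalyst is the reagent charged in the smaller amount, so I wrote its balance. I supposed that free catalyst is lost in pairs, and that starting material falls pseudo-first-order at the pace of the free catalyst. With f as the fraction of the charge not yet product, some inverse power of f, less one, should then climb in step with catalyst charged times time.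

I tried the square and called the inverse square of f, less one, the tally, here 2.92 from the last red reading, with its scatter. Red gave 1.01 at 10.0 min. Green gave 8.24 at 25.0 min, where a loading of 3 mol% against 1 mol% promised 8.76.

I scaled the tally by loading times charge and by the time from the middle of the feed. For Monday's it came to 2.53, which is 46.8% product, and Friday's reached 77.6%, more than Monday's. So I ranked the flasks by charge, highest charge first.

Your forecast put the two dilute flasks first: Saturday's > Monday's > Tuesday's > Sunday's > Friday's, from 74% down to 67%, on the ground that “Dilute flasks win slightly”.

The simulation gave Friday's > Sunday's > Tuesday's > Saturday's > Monday's, from 78.5% down to 49.0%.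

    starting material + free catalyst → catalyst intermediate (k = 0.170 L mol⁻¹ s⁻¹)
    catalyst intermediate ⇌ free catalyst + product (K = 29.0 M, k = 0.380 s⁻¹)
    2 free catalyst → spent catalyst (k = 0.170 L mol⁻¹ s⁻¹)

Monday's 49.0% makes its tally 2.84, where I had 2.53. In Monday's at 11.6 min, free catalyst entered the step to catalyst intermediate 38 times as fast as it went to spent catalyst, and at 40.0 min 53 times as fast. Even so, by 40.0 min spent catalyst stood at 74.7% of the catalyst charged, with 51.0% of the starting material left. For the neighbour of Monday's with 1.2 mol% of free catalyst, the tally promises 37.0% product; the computed flask gives 39.7%.

(The readings were computed from invented constants.)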